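With the quinone ring numbered C1(=O), C2(OH), C3(side chain), C4(=O), C5(OMe), C6(H), the ring is an enolized cyclohexane-1,2,4,5-tetraone: C1–C2 is an oxalyl unit lodged between C6 and C3, the two α-carbons of a 2,3-diketone (C5, C4). A double Claisen condensation of acyclic (12Z,15Z)-nonadeca-12,15-diene-2,3-dione with dimethyl oxalate therefore forms the C6–C1 and C2–C3 bonds and the complete ring, at its final oxidation level, in one operation. The diketone arises from undec-10-ynoic acid by propargylic coupling, Z-selective semihydrogenation and acyl-anion addition; selective etherification of the unhindered hydroxyl next to C6 completes the route.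

Key step: step 5

Assumption: 1-bromohex-2-yne (3) is taken as purchased; otherwise it is one step (PBr3) from commercial hex-2-yn-1-ol.

Step 1
Reactants: 1 undec-10-ynoic acid
Product: 2 N-methoxy-N-methylundec-10-ynamide
Conditions: CDI, CH2Cl2, rt; then MeNH(OMe)·HCl, rt
Reagents that add atoms: N,O-dimethylhydroxylamine hydrochloride, CNOC.Cl
Why: Weinreb amide formation through the acyl imidazolide (CDI activation, then aminolysis) is routine and leaves the terminal alkyne untouched.

Step 2
Reactants: 2 N-methoxy-N-methylundec-10-ynamide; 3 1-bromohex-2-yne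
Product: 4 N-methoxy-N-methylheptadeca-10,13-diynamide
Conditions: CuI, NaI, Cs2CO3, DMF, rt, Ar
Reagents that add atoms: none
Why: Monovalent-copper-mediated coupling of a terminal alkyne with a propargylic bromide (iodide-assisted substitution by the copper acetylide) should give the methylene-interrupted diyne under a carbonate base mild enough to avoid allene formation.

Step 3
Reactants: 4 N-methoxy-N-methylheptadeca-10,13-diynamide
Product: 5 (10Z,13Z)-N-methoxy-N-methylheptadeca-10,13-dienamide
Conditions: H2 (1 atm), Pd/CaCO3 poisoned with Pb(OAc)2, quinoline, EtOAc, rt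
Reagents that add atoms: none
Why: Lindlar-type semihydrogenation adds H2 syn to each alkyne on the poisoned palladium surface, so both alkenes should be Z, with quinoline and a measured uptake of two equivalents of H2 guarding against over-reduction and the amide N–O bond left intact.

Step 4
Reactants: 5 (10Z,13Z)-N-methoxy-N-methylheptadeca-10,13-dienamide; 6 ethyl vinyl ether
Product: 9 (12Z,15Z)-nonadeca-12,15-diene-2,3-dione, via 1-ethoxyvinyllithium 7 (not isolated), via ethoxy enone 8 (not isolated)
Conditions: 6, t-BuLi, THF, −78 to 0 °C; then 5, −78 to 0 °C; then 2 M HCl, THF, rt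
Reagents that add atoms: water, O
Why: Weinreb ketone synthesis with 1-ethoxyvinyllithium as an acetyl-anion equivalent stops at the chelated tetrahedral intermediate, and dilute acid should then release the enone and hydrolyse its enol ether to the 1,2-diketone without touching the Z,Z-diene.

Step 5
Reactants: 9 (12Z,15Z)-nonadeca-12,15-diene-2,3-dione; 10 dimethyl oxalate
Product: 12 2,5-dihydroxy-3-[(8Z,11Z)-pentadeca-8,11-dien-1-yl]cyclohexa-2,5-diene-1,4-dione, via oxalyl monoadduct 11 (not isolated)
Conditions: NaOMe (4 equiv), 10 (1.5 equiv), MeOH–THF, 9 added slowly at 0 °C, then 50 °C; then 1 M HCl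
Reagents that add atoms: none
Why: Methoxide enolizes the methyl terminus of 9 (the future C6), which attacks dimethyl oxalate in a crossed Claisen condensation (C6–C1 bond) to give enolate 11; enolization at the chain-bearing α'-methylene (the future C3) then closes the ring on the remaining ester carbonyl (C2–C3 bond), and the cyclohexane-1,2,4,5-tetraone so formed is drained as the doubly vinylogous carboxylate dianion of 12, which should drive both condensations. The closest known reaction types are the double Claisen (oxalate) annulation of ketones bearing two α-CH groups to cyclic polyketones and the self-condensation of α-keto esters to 3,6-dialkyl-2,5-dihydroxybenzoquinones. The six-membered ring closes by a 6-(enolexo)-exo-trig acyl substitution (Dieckmann mode). No stereocentre is created, and the bis-allylic methylene of the Z,Z-diene is not acidic enough for NaOMe at 50 °C, so the alkene geometry should be preserved. The step needs cross- over self-condensation of the diketone, which the non-enolizable oxalate held in excess during slow addition of 9 should secure; the order of the two acylations is immaterial because both converge on the same ring.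

Step 6
Reactants: 12 2,5-dihydroxy-3-[(8Z,11Z)-pentadeca-8,11-dien-1-yl]cyclohexa-2,5-diene-1,4-dione
Product: 13 sorgoleone-360, 2-hydroxy-5-methoxy-3-[(8Z,11Z)-pentadeca-8,11-dien-1-yl]cyclohexa-2,5-diene-1,4-dione
Conditions: HCl (1.25 M in MeOH), 40 °C
Reagents that add atoms: methanol, CO
Why: Fischer-type etherification of a vinylogous carboxylic acid (acid-catalysed addition–elimination of methanol) should occur only at the unhindered hydroxy-enone unit flanking C6–H, whose two oxygens are equivalent by the mirror plane through C3 and C6, while the unit flanking the side chain is shielded, in line with the known inertness of 3-alkyl-2-hydroxyquinones to methanolic acid.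

Compound list
1 | undec-10-ynoic acid | C#CCCCCCCCCC(=O)O | starting material
2 | N-methoxy-N-methylundec-10-ynamide | C#CCCCCCCCCC(=O)N(C)OC | intermediate
3 | 1-bromohex-2-yne | CCCC#CCBr | starting material
4 | N-methoxy-N-methylheptadeca-10,13-diynamide | CCCC#CCC#CCCCCCCCCC(=O)N(C)OC | intermediate
5 | (10Z,13Z)-N-methoxy-N-methylheptadeca-10,13-dienamide | CCC/C=C\C/C=C\CCCCCCCCC(=O)N(C)OC | intermediate
6 | ethyl vinyl ether | C=COCC | starting material
7 | 1-ethoxyvinyllithium | [Li]C(=C)OCC | intermediate (not isolated)
8 | (12Z,15Z)-2-ethoxynonadeca-1,12,15-trien-3-one | CCC/C=C\C/C=C\CCCCCCCCC(=O)C(=C)OCC | intermediate (not isolated)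
9 | (12Z,15Z)-nonadeca-12,15-diene-2,3-dione | CCC/C=C\C/C=C\CCCCCCCCC(=O)C(C)=O | intermediate
10 | dimethyl oxalate | COC(=O)C(=O)OC | starting material
11 | methyl (14Z,17Z)-2,4,5-trioxohenicosa-14,17-dienoate (present as its sodium enolate) | CCC/C=C\C/C=C\CCCCCCCCC(=O)C(=O)CC(=O)C(=O)OC | intermediate (not isolated)
12 | 2,5-dihydroxy-3-[(8Z,11Z)-pentadeca-8,11-dien-1-yl]cyclohexa-2,5-diene-1,4-dione | CCC/C=C\C/C=C\CCCCCCCC1=C(O)C(=O)C=C(O)C1=O | intermediate
13 | sorgoleone-360, 2-hydroxy-5-methoxy-3-[(8Z,11Z)-pentadeca-8,11-dien-1-yl]cyclohexa-2,5-diene-1,4-dione | CCC/C=C\C/C=C\CCCCCCCC1=C(O)C(=O)C=C(OC)C1=O | target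

Total step count: 6
Longest linear sequence: 6 steps (1 to 13)

Steps most likely to fail

Step 5. Base-mediated self-condensation (aldol oligomerization) of the enolizable diketone may outrun its interception by the oxalate, or the sequence may stall after the first acylation. The fallback gives up the oxalate annulation and attaches the side chain to a preformed ring; it sets out from 3 and returns at 12. 1-Bromohex-2-yne 3 would be coupled with commercial non-8-yn-1-ol (CuI, NaI, Cs2CO3, DMF) to pentadeca-8,11-diyn-1-ol F1. Semihydrogenation as in step 3 would give (8Z,11Z)-pentadeca-8,11-dien-1-ol F2, and Dess–Martin oxidation in CH2Cl2 would give (8Z,11Z)-pentadeca-8,11-dienal F3. Organocatalytic three-component reductive alkylation of commercial 2,5-dihydroxy-1,4-benzoquinone with F3 and Hantzsch ester (L-proline cat., CH2Cl2, rt) would then give 12. This is a Knoevenagel condensation followed by conjugate hydride transfer, a reaction type established for 3-alkyl-2,5-dihydroxybenzoquinones.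

Step 6. Site selectivity may be lost (etherification at the hindered unit or at both units), or conversion may stop short at equilibrium. The fallback sets out from 12 and returns at 13. Exhaustive O-methylation (Me2SO4, K2CO3, acetone) would give 2,5-dimethoxy-3-[(8Z,11Z)-pentadeca-8,11-dien-1-yl]cyclohexa-2,5-diene-1,4-dione F4. Selective acid hydrolysis (aqueous HClO4, THF, rt) of the sterically compressed methoxy group next to the side chain would then give 13; this selectivity is known for 3-alkyl-2,5-dimethoxybenzoquinones.

Step 4. Metalation of the vinyl ether may be incomplete, and acid-promoted polymerization or self-aldol reaction may set in during unmasking of the enol ether. The fallback replaces the vinyl ether by a dithiane acyl-anion equivalent; it sets out from 5 and returns at 9. Addition of 2-lithio-2-methyl-1,3-dithiane (2-methyl-1,3-dithiane, n-BuLi, THF, −30 °C) to 5 would give (10Z,13Z)-1-(2-methyl-1,3-dithian-2-yl)heptadeca-10,13-dien-1-one F5. Alkylative dithiane hydrolysis (MeI, CaCO3, aqueous MeCN, 40 °C) would then give 9.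

Further compounds
F1 | step 5 | pentadeca-8,11-diyn-1-ol | CCCC#CCC#CCCCCCCCO
F2 | step 5 | (8Z,11Z)-pentadeca-8,11-dien-1-ol | CCC/C=C\C/C=C\CCCCCCCO
F3 | step 5 | (8Z,11Z)-pentadeca-8,11-dienal | CCC/C=C\C/C=C\CCCCCCC=O
F4 | step 6 | 2,5-dimethoxy-3-[(8Z,11Z)-pentadeca-8,11-dien-1-yl]cyclohexa-2,5-diene-1,4-dione | CCC/C=C\C/C=C\CCCCCCCC1=C(OC)C(=O)C=C(OC)C1=O
F5 | step 4 | (10Z,13Z)-1-(2-methyl-1,3-dithian-2-yl)heptadeca-10,13-dien-1-one | CCC/C=C\C/C=C\CCCCCCCCC(=O)C1(C)SCCCS1
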